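The ten-membered lactone (ring atoms O1, C2–C10) is opened at O1–C2, and the α-acyloxy carbonyl unit C2(=O)–C3(H)–O-acyl that remains is the direct imprint of a Passerini reaction. A chiral phosphoric acid therefore unites a C3–C13 aldehyde, a convertible isocyanide carbon (C2) and mono-tert-butyl muconate, forming the C2–C3 bond, the C3–O acyl bond and the 3R centre in one operation with the side chain already differentiated. The aldehyde is an (E)-4-enal bearing the D-tartrate-derived C8/C9 acetonide and a C10 triethylsilyl ether; the anilide is later unmasked through its N-acylindole to the acid, which is closed by Shiina lactonisation.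

Key step: step 14

Assumption: the phosphoric acid enantiomer is taken to be the one that favours the 3R adduct; because C8–C10 are too remote to bias C3, the face is chosen by the catalyst.

Step 1
Reactants: 1 dimethyl (4S,5S)-2,2-dimethyl-1,3-dioxolane-4,5-dicarboxylate
Product: 2 (4S,5S)-N4,N4,N5,N5,2,2-hexamethyl-1,3-dioxolane-4,5-dicarboxamide
Conditions: Me2NH (2 M in MeOH, excess), rt
Reagents that add atoms: dimethylamine, CNC
Why: Ester aminolysis of the α-alkoxy-activated methyl esters by excess dimethylamine should proceed at room temperature, and the trans-dioxolane stereocentres (already the thermodynamically preferred arrangement) are untouched.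

Step 2
Reactants: 2 bis(dimethylamide); 3 n-propylmagnesium bromide
Product: 4 (4S,5S)-5-butanoyl-N,N,2,2-tetramethyl-1,3-dioxolane-4-carboxamide
Conditions: n-PrMgBr (1.5 equiv), THF, −15 °C; aq. NH4Cl
Reagents that add atoms: none
Why: Grignard mono-addition to a tertiary amide, in which the first addition gives a magnesium-chelated tetrahedral adduct that persists until work-up and shuts down the second amide, should desymmetrise the C2-symmetric diamide to the propyl ketone (C10–C13 installed).

Step 3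
Reactants: 4 keto amide
Product: 5 (4S,5R)-5-[(1R)-1-hydroxybutyl]-N,N,2,2-tetramethyl-1,3-dioxolane-4-carboxamide
Conditions: Zn(BH4)2, Et2O, −30 to 0 °C; aq. NH4Cl
Reagents that add atoms: none
Why: Chelation-controlled (Cram-chelate) ketone reduction, in which zinc bridges the ketone oxygen and the neighbouring dioxolane oxygen at C9 and hydride enters from the face opposite C8, should give the 9,10-anti carbinol (10R) that the target requires, while the tertiary amide is inert to Zn(BH4)2.

Step 4
Reactants: 5 anti hydroxy amide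
Product: 6 (4S,5S)-N,N,2,2-tetramethyl-5-[(1R)-1-(triethylsilyloxy)butyl]-1,3-dioxolane-4-carboxamide
Conditions: Et3SiCl, imidazole, DMF, 0 °C to rt
Reagents that add atoms: chlorotriethylsilane, CC[Si](Cl)(CC)CC
Why: Imidazole-mediated silylation of the secondary alcohol masks the C10 hydroxyl for the organometallic, Claisen and hydride steps and leaves a group that mild aqueous acid removes later.

Step 5
Reactants: 6 silyl ether amide
Product: 7 (4S,5S)-2,2-dimethyl-5-[(1R)-1-(triethylsilyloxy)butyl]-1,3-dioxolane-4-carbaldehyde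
Conditions: Cp2Zr(H)Cl (1.5 equiv), THF, rt; aqueous work-up
Reagents that add atoms: none
Why: Schwartz-reagent reduction of a tertiary amide stops at the zirconium-bound hemiaminal, which should release the aldehyde on work-up without over-reduction, and the trans-dioxolane keeps C8 from epimerising.

Step 6
Reactants: 7 aldehyde; 8 vinylmagnesium bromide
Product: 9 1-{(4R,5S)-2,2-dimethyl-5-[(1R)-1-(triethylsilyloxy)butyl]-1,3-dioxolan-4-yl}prop-2-en-1-ol (both C1 epimers)
Conditions: CH2=CHMgBr, THF, −78 to 0 °C; aq. NH4Cl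
Reagents that add atoms: none
Why: Grignard 1,2-addition to the aldehyde gives the C5–C13 vinyl carbinol, whose configuration at C7 is of no consequence because the next step turns C7 into an alkene carbon.

Step 7
Reactants: 9 vinyl carbinol; 10 triethyl orthoacetate
Product: 11 ethyl (4E)-5-{(4R,5S)-2,2-dimethyl-5-[(1R)-1-(triethylsilyloxy)butyl]-1,3-dioxolan-4-yl}pent-4-enoate
Conditions: MeC(OEt)3 (excess), EtCO2H (cat.), 140 °C, EtOH distilled off
Reagents that add atoms: none
Why: Johnson–Claisen rearrangement, whose [3,3]-sigmatropic shift runs through a chair transition state with the dioxolanyl group equatorial, should converge both carbinol epimers on the (E)-C6=C7 alkene while adding C4 and C3.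

Step 8
Reactants: 11 ethyl ester
Product: 12 (4E)-5-{(4R,5S)-2,2-dimethyl-5-[(1R)-1-(triethylsilyloxy)butyl]-1,3-dioxolan-4-yl}pent-4-enal
Conditions: i-Bu2AlH (1.05 equiv), CH2Cl2, −78 °C; aq. potassium sodium tartrate
Reagents that add atoms: none
Why: Partial ester reduction with i-Bu2AlH at −78 °C, where the tetrahedral aluminium adduct is stable until hydrolytic work-up, should deliver the aldehyde without touching the silyl ether, acetonide or alkene.

Step 9
Reactants: 13 (2E,4E)-hexa-2,4-dienedioic acid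
Product: 14 (2E,4E)-6-tert-butoxy-6-oxohexa-2,4-dienoic acid
Conditions: Me2NCH(Ot-Bu)2 (1.0 equiv), DMF/toluene, 80 °C
Reagents that add atoms: N,N-dimethylformamide di-tert-butyl acetal, CN(C)C(OC(C)(C)C)OC(C)(C)C
Why: Statistical mono-esterification of the symmetric diacid by tert-butyl transfer from the protonated formamide acetal gives the half-ester, which is separated from unreacted diacid and neutral diester by bicarbonate extraction.

Step 10
Reactants: 15 2-nitrotoluene
Product: 17 1-(2,2-dimethoxyethyl)-2-nitrobenzene, via enamine 16 (not isolated)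
Conditions: Me2NCH(OMe)2, DMF, 140 °C; then MeOH, Me3SiCl, 65 °C
Reagents that add atoms: N,N-dimethylformamide dimethyl acetal, COC(OC)N(C)C; methanol, CO
Why: Leimgruber–Batcho-type condensation of the nitro-activated benzylic methyl group with the formamide acetal gives the enamine, and acid-mediated methanolysis of its iminium form exchanges dimethylamine for two methoxy groups.

Step 11
Reactants: 17 nitro acetal
Product: 18 2-(2,2-dimethoxyethyl)aniline
Conditions: H2 (1 atm), 10% Pd/C, MeOH, rt
Reagents that add atoms: none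
Why: Catalytic hydrogenation of the aromatic nitro group under neutral conditions leaves the dimethyl acetal intact.

Step 12
Reactants: 18 aniline acetal
Product: 19 N-[2-(2,2-dimethoxyethyl)phenyl]formamide
Conditions: acetic formic anhydride, pyridine, CH2Cl2, 0 °C
Reagents that add atoms: acetic formic anhydride, CC(=O)OC=O
Why: N-Formylation of the aniline at the more electrophilic formyl carbon of the mixed anhydride, with pyridine as buffer so that the acetal is not ionised.

Step 13
Reactants: 19 formamide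
Product: 20 1-(2,2-dimethoxyethyl)-2-isocyanobenzene
Conditions: POCl3, Et3N, CH2Cl2, −20 to 0 °C
Reagents that add atoms: none
Why: Dehydration of the formamide with POCl3 and amine base (Ugi isocyanide synthesis) runs under basic conditions that preserve the acetal.

Step 14
Reactants: 12 C3–C13 aldehyde; 14 mono-tert-butyl muconate; 20 convertible isocyanide
Product: 21 1-tert-butyl 6-[(2R,5E)-1-{[2-(2,2-dimethoxyethyl)phenyl]amino}-6-{(4R,5S)-2,2-dimethyl-5-[(1R)-1-(triethylsilyloxy)butyl]-1,3-dioxolan-4-yl}-1-oxohex-5-en-2-yl] (2E,4E)-hexa-2,4-dienedioate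
Conditions: 3,3′-bis(2,4,6-triisopropylphenyl)-1,1′-binaphthyl-2,2′-diyl hydrogen phosphate (10 mol%, the enantiomer that gives the 3R adduct), CHCl3 (0.5 M), 0 °C to rt
Reagents that add atoms: none
Why: The phosphoric acid binds the carboxylic acid 14 and the aldehyde 12 in a hydrogen-bonded assembly, the isocyanide carbon of 20 (future C2) adds to one face of the C3 carbonyl, the transient nitrilium ion is captured by the muconate carboxylate, and Mumm O-to-O acyl transfer delivers the α-acyloxy anilide, so the C2–C3 and C3–O(acyl) bonds form in one flask. The closest known reaction type is the chiral phosphoric acid-catalysed enantioselective three-component Passerini reaction of aliphatic aldehydes, carboxylic acids and isocyanides. No ring closes. The new C3 centre (3R) is set by the catalyst, which shields one face of the activated aldehyde, because the resident centres at C8–C10 lie five or more bonds away and cannot compete. The step needs facial selectivity at C3 and chemoselectivity for the single free carboxyl; the unbranched C4 methylene next to the aldehyde, the tert-butyl mask on the second carboxyl and the weak acidity of the medium, which should leave acetal, acetonide and silyl ether untouched, secure both.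

Step 15
Reactants: 21 α-acyloxy anilide
Product: 22 1-tert-butyl 6-[(2R,5E)-6-{(4R,5S)-2,2-dimethyl-5-[(1R)-1-(triethylsilyloxy)butyl]-1,3-dioxolan-4-yl}-1-(1H-indol-1-yl)-1-oxohex-5-en-2-yl] (2E,4E)-hexa-2,4-dienedioate
Conditions: camphor-10-sulfonic acid (10 mol%), quinoline (15 mol%), toluene, 90 °C
Reagents that add atoms: none
Why: Acid-mediated indole-forming activation of a convertible 2-(2,2-dimethoxyethyl)anilide, in which the acetal ionises, the amide nitrogen closes the five-membered ring and loss of a second methanol aromatises, should give the N-acylindole while the quinolinium buffer spares tert-butyl ester, acetonide and silyl ether.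

Step 16
Reactants: 22 N-acylindole
Product: 24 (2R,5E)-2-{[(2E,4E)-6-tert-butoxy-6-oxohexa-2,4-dienoyl]oxy}-6-{(4R,5R)-5-[(1R)-1-hydroxybutyl]-2,2-dimethyl-1,3-dioxolan-4-yl}hex-5-enoic acid, via silyl ether acid 23 (not isolated)
Conditions: LiOH, H2O2, THF/H2O, 0 °C; Me2S; then AcOH/THF/H2O (3:1:1), rt
Reagents that add atoms: hydrogen peroxide, OO
Why: Chemoselective perhydrolysis of an activated amide (as in lithium hydroperoxide cleavage of N-acyl oxazolidinones) should attack the N-acylindole carbonyl, which lacks amide resonance, far faster than the conjugated C3 ester or the tert-butyl ester, and aqueous acetic acid then hydrolyses the triethylsilyl ether without opening the acetonide.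

Step 17
Reactants: 24 seco acid
Product: 25 1-tert-butyl 6-[(3R,6E,8R,9R,10R)-8,9-(isopropylidenedioxy)-2-oxo-10-propyl-3,4,5,8,9,10-hexahydro-2H-oxecin-3-yl] (2E,4E)-hexa-2,4-dienedioate
Conditions: 2-methyl-6-nitrobenzoic anhydride, 4-(dimethylamino)pyridine, CH2Cl2 (1 mM, slow addition), rt
Reagents that add atoms: none
Why: Shiina macrolactonisation, in which the mixed anhydride is relayed by 4-(dimethylamino)pyridine to the only free hydroxyl (C10) under high dilution at room temperature, should close the ten-membered ring with retention at C10 and without a base strong enough to epimerise C3.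

Step 18
Reactants: 25 protected lactone
Product: 26 (2E,4E)-6-{[(3R,6E,8R,9S,10R)-8,9-dihydroxy-2-oxo-10-propyl-3,4,5,8,9,10-hexahydro-2H-oxecin-3-yl]oxy}-6-oxohexa-2,4-dienoic acid
Conditions: CF3CO2H/H2O (9:1), 0 °C to rt
Reagents that add atoms: none
Why: Acidolysis with aqueous trifluoroacetic acid should hydrolyse the isopropylidene acetal and cleave the tert-butyl ester by loss of 2-methylpropene in one operation, while the lactone and the dienoate ester are stable to acid.

Compound list
1 | dimethyl (4S,5S)-2,2-dimethyl-1,3-dioxolane-4,5-dicarboxylate [(+)-dimethyl 2,3-O-isopropylidene-D-tartrate] | COC(=O)[C@H]1OC(C)(C)O[C@@H]1C(=O)OC | starting material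
2 | (4S,5S)-N4,N4,N5,N5,2,2-hexamethyl-1,3-dioxolane-4,5-dicarboxamide | CN(C)C(=O)[C@H]1OC(C)(C)O[C@@H]1C(=O)N(C)C | intermediate
3 | n-propylmagnesium bromide | CCC[Mg]Br | starting material
4 | (4S,5S)-5-butanoyl-N,N,2,2-tetramethyl-1,3-dioxolane-4-carboxamide | CN(C)C(=O)[C@H]1OC(C)(C)O[C@@H]1C(=O)CCC | intermediate
5 | (4S,5R)-5-[(1R)-1-hydroxybutyl]-N,N,2,2-tetramethyl-1,3-dioxolane-4-carboxamide | CN(C)C(=O)[C@H]1OC(C)(C)O[C@@H]1[C@H](O)CCC | intermediate
6 | (4S,5S)-N,N,2,2-tetramethyl-5-[(1R)-1-(triethylsilyloxy)butyl]-1,3-dioxolane-4-carboxamide | CN(C)C(=O)[C@H]1OC(C)(C)O[C@@H]1[C@H](O[Si](CC)(CC)CC)CCC | intermediate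
7 | (4S,5S)-2,2-dimethyl-5-[(1R)-1-(triethylsilyloxy)butyl]-1,3-dioxolane-4-carbaldehyde | O=C[C@H]1OC(C)(C)O[C@@H]1[C@H](O[Si](CC)(CC)CC)CCC | intermediate
8 | vinylmagnesium bromide | C=C[Mg]Br | starting material
9 | 1-{(4R,5S)-2,2-dimethyl-5-[(1R)-1-(triethylsilyloxy)butyl]-1,3-dioxolan-4-yl}prop-2-en-1-ol, both C1 epimers (C5–C13 vinyl carbinol) | C=CC(O)[C@H]1OC(C)(C)O[C@@H]1[C@H](O[Si](CC)(CC)CC)CCC | intermediate
10 | triethyl orthoacetate | CC(OCC)(OCC)OCC | starting material
11 | ethyl (4E)-5-{(4R,5S)-2,2-dimethyl-5-[(1R)-1-(triethylsilyloxy)butyl]-1,3-dioxolan-4-yl}pent-4-enoate | CCOC(=O)CC/C=C/[C@H]1OC(C)(C)O[C@@H]1[C@H](O[Si](CC)(CC)CC)CCC | intermediate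
12 | (4E)-5-{(4R,5S)-2,2-dimethyl-5-[(1R)-1-(triethylsilyloxy)butyl]-1,3-dioxolan-4-yl}pent-4-enal (C3–C13 aldehyde) | O=CCC/C=C/[C@H]1OC(C)(C)O[C@@H]1[C@H](O[Si](CC)(CC)CC)CCC | intermediate
13 | (2E,4E)-hexa-2,4-dienedioic acid [(E,E)-muconic acid] | OC(=O)/C=C/C=C/C(=O)O | starting material
14 | (2E,4E)-6-tert-butoxy-6-oxohexa-2,4-dienoic acid | OC(=O)/C=C/C=C/C(=O)OC(C)(C)C | intermediate
15 | 2-nitrotoluene | Cc1ccccc1[N+](=O)[O-] | starting material
16 | (E)-N,N-dimethyl-2-(2-nitrophenyl)ethenamine | CN(C)/C=C/c1ccccc1[N+](=O)[O-] | intermediate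
17 | 1-(2,2-dimethoxyethyl)-2-nitrobenzene | COC(OC)Cc1ccccc1[N+](=O)[O-] | intermediate
18 | 2-(2,2-dimethoxyethyl)aniline | COC(OC)Cc1ccccc1N | intermediate
19 | N-[2-(2,2-dimethoxyethyl)phenyl]formamide | COC(OC)Cc1ccccc1NC=O | intermediate
20 | 1-(2,2-dimethoxyethyl)-2-isocyanobenzene | [C-]#[N+]c1ccccc1CC(OC)OC | intermediate
21 | 1-tert-butyl 6-[(2R,5E)-1-{[2-(2,2-dimethoxyethyl)phenyl]amino}-6-{(4R,5S)-2,2-dimethyl-5-[(1R)-1-(triethylsilyloxy)butyl]-1,3-dioxolan-4-yl}-1-oxohex-5-en-2-yl] (2E,4E)-hexa-2,4-dienedioate | O=C(Nc1ccccc1CC(OC)OC)[C@H](OC(=O)/C=C/C=C/C(=O)OC(C)(C)C)CC/C=C/[C@H]1OC(C)(C)O[C@@H]1[C@H](O[Si](CC)(CC)CC)CCC | intermediate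
22 | 1-tert-butyl 6-[(2R,5E)-6-{(4R,5S)-2,2-dimethyl-5-[(1R)-1-(triethylsilyloxy)butyl]-1,3-dioxolan-4-yl}-1-(1H-indol-1-yl)-1-oxohex-5-en-2-yl] (2E,4E)-hexa-2,4-dienedioate | O=C(n1ccc2ccccc12)[C@H](OC(=O)/C=C/C=C/C(=O)OC(C)(C)C)CC/C=C/[C@H]1OC(C)(C)O[C@@H]1[C@H](O[Si](CC)(CC)CC)CCC | intermediate
23 | (2R,5E)-2-{[(2E,4E)-6-tert-butoxy-6-oxohexa-2,4-dienoyl]oxy}-6-{(4R,5S)-2,2-dimethyl-5-[(1R)-1-(triethylsilyloxy)butyl]-1,3-dioxolan-4-yl}hex-5-enoic acid | OC(=O)[C@H](OC(=O)/C=C/C=C/C(=O)OC(C)(C)C)CC/C=C/[C@H]1OC(C)(C)O[C@@H]1[C@H](O[Si](CC)(CC)CC)CCC | intermediate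
24 | (2R,5E)-2-{[(2E,4E)-6-tert-butoxy-6-oxohexa-2,4-dienoyl]oxy}-6-{(4R,5R)-5-[(1R)-1-hydroxybutyl]-2,2-dimethyl-1,3-dioxolan-4-yl}hex-5-enoic acid | OC(=O)[C@H](OC(=O)/C=C/C=C/C(=O)OC(C)(C)C)CC/C=C/[C@H]1OC(C)(C)O[C@@H]1[C@H](O)CCC | intermediate
25 | 1-tert-butyl 6-[(3R,6E,8R,9R,10R)-8,9-(isopropylidenedioxy)-2-oxo-10-propyl-3,4,5,8,9,10-hexahydro-2H-oxecin-3-yl] (2E,4E)-hexa-2,4-dienedioate (trans-fused C8/C9 acetonide; the 9R label differs from 9S of the target only through ligand ranking) | CCC[C@H]1OC(=O)[C@H](OC(=O)/C=C/C=C/C(=O)OC(C)(C)C)CC/C=C/[C@H]2OC(C)(C)O[C@H]12 | intermediate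
26 | (2E,4E)-6-{[(3R,6E,8R,9S,10R)-8,9-dihydroxy-2-oxo-10-propyl-3,4,5,8,9,10-hexahydro-2H-oxecin-3-yl]oxy}-6-oxohexa-2,4-dienoic acid | CCC[C@H]1OC(=O)[C@H](OC(=O)/C=C/C=C/C(=O)O)CC/C=C/[C@@H](O)[C@@H]1O | target

Total step count: 18. Longest linear sequence: 13 steps (steps 1–8 and 14–18).

Steps most likely to fail

Step 14. Facial selectivity at C3 may be poor, or the aryl isocyanide may couple sluggishly under weak-acid catalysis. The fallback separates bond formation from stereocontrol. From 12 and 20, a Passerini-type addition with CF3CO2H and pyridine in CH2Cl2, followed by aqueous NaHCO3 work-up, should give the α-hydroxy anilide as a C3 epimer mixture F1. Dess–Martin periodinane oxidises it to the α-keto anilide F2. Catalyst-controlled transfer hydrogenation with RuCl(p-cymene)[TsNCH(Ph)CH(Ph)NH2] (the ligand enantiomer that gives the 3R alcohol) and HCO2H/Et3N gives the (2R)-α-hydroxy anilide F3. Carbodiimide esterification of F3 with 14 (N-(3-dimethylaminopropyl)-N′-ethylcarbodiimide hydrochloride, 4-(dimethylamino)pyridine) comes back to the route at 21.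

Step 17. Intermolecular esterification (diolide and oligomer formation) may outrun closure of the ten-membered ring, or the activated α-acyloxy acyl donor may epimerise at C3. The fallback replaces in situ mixed-anhydride activation by an isolated thioester and metal-assisted closure without amine base. From 24, 2,2′-dipyridyl disulfide and PPh3 give the S-pyridin-2-yl thioester F4, which is cyclised under high dilution with AgOSO2CF3 in toluene (Corey–Nicolaou–Gerlach double activation) and rejoins the route at 25.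

Step 3. Diastereofacial control may be poor if zinc is sequestered by the amide instead of forming the five-membered chelate with the dioxolane oxygen. The fallback sets C10 by inversion. From 4, LiBH(s-Bu)3 in THF at −78 °C (Felkin–Anh control) should give the 9,10-syn alcohol F5. Mitsunobu reaction with 4-nitrobenzoic acid (PPh3, diisopropyl azodicarboxylate) inverts C10 to the anti 4-nitrobenzoate F6, and K2CO3/MeOH returns to the route at 5.

Further compounds
F1 | step 14 | (5E)-N-[2-(2,2-dimethoxyethyl)phenyl]-6-{(4R,5S)-2,2-dimethyl-5-[(1R)-1-(triethylsilyloxy)butyl]-1,3-dioxolan-4-yl}-2-hydroxyhex-5-enamide, both C2 epimers | O=C(Nc1ccccc1CC(OC)OC)C(O)CC/C=C/[C@H]1OC(C)(C)O[C@@H]1[C@H](O[Si](CC)(CC)CC)CCC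
F2 | step 14 | (5E)-N-[2-(2,2-dimethoxyethyl)phenyl]-6-{(4R,5S)-2,2-dimethyl-5-[(1R)-1-(triethylsilyloxy)butyl]-1,3-dioxolan-4-yl}-2-oxohex-5-enamide | O=C(Nc1ccccc1CC(OC)OC)C(=O)CC/C=C/[C@H]1OC(C)(C)O[C@@H]1[C@H](O[Si](CC)(CC)CC)CCC
F3 | step 14 | (2R,5E)-N-[2-(2,2-dimethoxyethyl)phenyl]-6-{(4R,5S)-2,2-dimethyl-5-[(1R)-1-(triethylsilyloxy)butyl]-1,3-dioxolan-4-yl}-2-hydroxyhex-5-enamide | O=C(Nc1ccccc1CC(OC)OC)[C@H](O)CC/C=C/[C@H]1OC(C)(C)O[C@@H]1[C@H](O[Si](CC)(CC)CC)CCC
F4 | step 17 | 1-tert-butyl 6-[(2R,5E)-6-{(4R,5R)-5-[(1R)-1-hydroxybutyl]-2,2-dimethyl-1,3-dioxolan-4-yl}-1-oxo-1-(pyridin-2-ylsulfanyl)hex-5-en-2-yl] (2E,4E)-hexa-2,4-dienedioate | O=C(Sc1ccccn1)[C@H](OC(=O)/C=C/C=C/C(=O)OC(C)(C)C)CC/C=C/[C@H]1OC(C)(C)O[C@@H]1[C@H](O)CCC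
F5 | step 3 | (4S,5R)-5-[(1S)-1-hydroxybutyl]-N,N,2,2-tetramethyl-1,3-dioxolane-4-carboxamide | CN(C)C(=O)[C@H]1OC(C)(C)O[C@@H]1[C@@H](O)CCC
F6 | step 3 | (1R)-1-[(4R,5S)-5-(dimethylcarbamoyl)-2,2-dimethyl-1,3-dioxolan-4-yl]butyl 4-nitrobenzoate | CN(C)C(=O)[C@H]1OC(C)(C)O[C@@H]1[C@H](OC(=O)c1ccc(cc1)[N+](=O)[O-])CCC
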